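**Strategy.** The pyran ring C (O1–C2–C3–C4–C4a–C8a) is not closed as such. Its only unsubstituted carbon, the C3 methylene between the two stereogenic benzylic carbons C2 and C4, is inserted into the furan C2=C3 bond of 6-benzyloxybenzofuran by chlorocarbene addition and electrocyclic ring opening. This one-carbon ring expansion gives the benzopyrylium oxidation level, in which C2 and C4 are latent electrophiles. C2 is then arylated under catalyst control (boronate addition to the chromene acetal). C4 is arylated last by trans-selective Friedel–Crafts hydroarylation with dodecanoylphloroglucinol, followed by hydrogenolysis.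

Key step: step 2

Remark: the sense of induction in step 3 is assigned by analogy with related aryl boronate additions to chromene acetals; if the D-tartaric acid derived catalyst should deliver the (R)-chromene, its enantiomer from L-tartaric acid is used instead.

Step 1
Reactants: 1 benzofuran-6-ol
Product: 2 6-(benzyloxy)-1-benzofuran
Conditions: BnBr, K2CO3, DMF, rt
Reagents that add atoms: benzyl bromide BrCc1ccccc1
Why: Williamson etherification (SN2 of the phenoxide on benzyl bromide) masks O-6 as an electron-donating ether that should survive the base, Lewis acid and Brønsted acid of the later steps and is removed by hydrogenolysis at the end.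

Step 2
Reactants: 2 6-(benzyloxy)-1-benzofuran
Product: 5 7-(benzyloxy)-2-ethoxy-2H-chromene (racemic), via chlorocyclopropane adduct 3 (not isolated), via chromenylium chloride 4 (not isolated)
Conditions: CH2Cl2 (excess), NaN(SiMe3)2, pentane, −20 °C → rt; then EtOH, K2CO3, 70 °C
Reagents that add atoms: dichloromethane ClCCl; ethanol CCO
Why: Chlorocarbene, formed by α-elimination from CH2Cl2, adds to the enol-ether-like C2=C3 bond of the furan ring (cheletropic [2+1] closure of the cyclopropane) to give 3; the endo chloride then ionises with disrotatory electrocyclic opening of the shared C1a–C6b bond, so that the carbene carbon is stitched in between the old furan C2 and C3 and the five-membered ring becomes the six-membered aromatic benzopyrylium ring of 4 (a ring expansion by one carbon, not a cyclisation). Ethanol then adds to C2 of 4 to give the acetal 5. The closest known reaction type is the Ciamician–Dennstedt-type halocarbene ring expansion of indoles, benzofurans and cyclic enol ethers. The only new stereocentre, the acetal carbon C2 of 5, is formed without control and is of no consequence because it is erased on ionisation in step 3. The step needs chemoselectivity for the furan C2=C3 bond over the benzenoid rings, which its enol ether character reinforced by the 6-benzyloxy group should secure, and the endo orientation of chlorine, which is the usual preference of chlorocarbenoid additions. Capture of ethanol at C4 instead of C2 would be harmless, since both ethers ionise to the same cation.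

Step 3
Reactants: 5 7-(benzyloxy)-2-ethoxy-2H-chromene; 6 [4-(benzyloxy)phenyl]boronic acid
Product: 9 (2S)-7-(benzyloxy)-2-[4-(benzyloxy)phenyl]-2H-chromene, via diethyl arylboronate 7 (not isolated), via chromenylium borate ion pair 8 (not isolated)
Conditions: 6, EtOH, 4 Å MS, PhMe, rt; then 5, (2S,3S)-tartaric acid mono(N,N-dibenzylamide) (5 mol %), Yb(OTf)3 (5 mol %), EtOAc, −20 °C
Reagents that add atoms: none
Why: Lewis-acid-assisted ionisation of the acetal regenerates the 7-benzyloxybenzopyrylium ion, and the electron-rich aryl group is transferred to C2 from the boronate after exchange onto the chiral dihydroxy acid (enantioselective Petasis-type boronate addition to a chromene acetal), so that C2 should be set as (S) by the catalyst.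

Step 4
Reactants: 10 phloroglucinol; 11 dodecanoyl chloride
Product: 12 1-(2,4,6-trihydroxyphenyl)dodecan-1-one
Conditions: AlCl3 (3 equiv), PhNO2, 80 °C; aq. HCl work-up
Reagents that add atoms: none
Why: Friedel–Crafts C-acylation of the symmetrical, highly activated triol should stop after one acyl group because the aryl ketone deactivates the ring.

Step 5
Reactants: 9 (2S)-7-(benzyloxy)-2-[4-(benzyloxy)phenyl]-2H-chromene; 12 1-(2,4,6-trihydroxyphenyl)dodecan-1-one
Product: 14 1-{3-[(2S,4R)-7-(benzyloxy)-2-[4-(benzyloxy)phenyl]-3,4-dihydro-2H-chromen-4-yl]-2,4,6-trihydroxyphenyl}dodecan-1-one, via flavan-4-ylium tosylate 13 (not isolated)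
Conditions: 12 (3 equiv), TsOH·H2O (20 mol %), 1,4-dioxane, 10 °C → rt, slow addition of 9
Reagents that add atoms: none
Why: Protonation of the styrenic C3=C4 bond at C3 gives the benzylic cation 13, stabilised by O1 and the para 7-benzyloxy group, and Friedel–Crafts alkylation by a free ring CH of 12 should follow by pseudoaxial attack on the half-chair cation from the face opposite to the pseudoequatorial C2 aryl group, which sets C4 as (R) with the 2,4-trans relationship (substrate control from C2).

Step 6
Reactants: 14 1-{3-[(2S,4R)-7-(benzyloxy)-2-[4-(benzyloxy)phenyl]-3,4-dihydro-2H-chromen-4-yl]-2,4,6-trihydroxyphenyl}dodecan-1-one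
Product: 15 (+)-myristinin A
Conditions: H2 (1 atm), 10 % Pd/C, EtOAc/MeOH, rt
Reagents that add atoms: none
Why: Hydrogenolysis of the two benzyl aryl ethers over palladium should leave the hydrogen-bonded aryl ketone, the cyclic benzylic ether C2–O1 and both stereocentres untouched, as is usual in flavan chemistry.

**Compound list**

1 | benzofuran-6-ol | Oc1ccc2ccoc2c1 | starting material
2 | 6-(benzyloxy)-1-benzofuran | c1cc2ccc(OCc3ccccc3)cc2o1 | intermediate
3 | 4-(benzyloxy)-1-chloro-1a,6b-dihydro-1H-cyclopropa[b][1]benzofuran (racemic, endo and exo chloride; not isolated) | ClC1C2Oc3cc(OCc4ccccc4)ccc3C12 | intermediate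
4 | 7-(benzyloxy)chromenylium chloride (not isolated) | [Cl-].c1cc2ccc(OCc3ccccc3)cc2[o+]c1 | intermediate
5 | 7-(benzyloxy)-2-ethoxy-2H-chromene (racemic) | CCOC1C=Cc2ccc(OCc3ccccc3)cc2O1 | intermediate
6 | [4-(benzyloxy)phenyl]boronic acid | OB(O)c1ccc(OCc2ccccc2)cc1 | starting material
7 | diethyl [4-(benzyloxy)phenyl]boronate (not isolated) | CCOB(OCC)c1ccc(OCc2ccccc2)cc1 | intermediate
8 | 7-(benzyloxy)chromenylium [4-(benzyloxy)phenyl]triethoxyborate ion pair (drawn without the chiral diol; not isolated) | c1cc2ccc(OCc3ccccc3)cc2[o+]c1.CCO[B-](OCC)(OCC)c1ccc(OCc2ccccc2)cc1 | intermediate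
9 | (2S)-7-(benzyloxy)-2-[4-(benzyloxy)phenyl]-2H-chromene | C1=C[C@@H](c2ccc(OCc3ccccc3)cc2)Oc2cc(OCc3ccccc3)ccc12 | intermediate
10 | phloroglucinol (benzene-1,3,5-triol) | Oc1cc(O)cc(O)c1 | starting material
11 | dodecanoyl chloride | CCCCCCCCCCCC(=O)Cl | starting material
12 | 1-(2,4,6-trihydroxyphenyl)dodecan-1-one | CCCCCCCCCCCC(=O)c1c(O)cc(O)cc1O | intermediate
13 | (2S)-7-(benzyloxy)-2-[4-(benzyloxy)phenyl]-3,4-dihydro-2H-chromen-4-ylium tosylate (not isolated) | [CH+]1C[C@@H](c2ccc(OCc3ccccc3)cc2)Oc2cc(OCc3ccccc3)ccc12.Cc1ccc(cc1)S(=O)(=O)[O-] | intermediate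
14 | 1-{3-[(2S,4R)-7-(benzyloxy)-2-[4-(benzyloxy)phenyl]-3,4-dihydro-2H-chromen-4-yl]-2,4,6-trihydroxyphenyl}dodecan-1-one | CCCCCCCCCCCC(=O)c1c(O)cc(O)c([C@@H]2C[C@@H](c3ccc(OCc4ccccc4)cc3)Oc3cc(OCc4ccccc4)ccc32)c1O | intermediate
15 | (+)-myristinin A, 1-{2,4,6-trihydroxy-3-[(2S,4R)-7-hydroxy-2-(4-hydroxyphenyl)-3,4-dihydro-2H-chromen-4-yl]phenyl}dodecan-1-one | CCCCCCCCCCCC(=O)c1c(O)cc(O)c([C@@H]2C[C@@H](c3ccc(O)cc3)Oc3cc(O)ccc32)c1O | target

**Step count.** Total steps: 6. Longest linear sequence: 5 steps (steps 1, 2, 3, 5, 6); step 4 prepares the acylphloroglucinol fragment.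

**Steps most likely to fail**

Step 2. Carbene transfer may be inefficient. The base may metalate the furan C2–H, the carbenoid may be consumed unproductively, or the adduct may form with exo chlorine, which cannot ionise with ring opening. The fallback sets out from 2 and uses a dihalocarbene, for which one halogen is necessarily endo. CHBr3 and KOt-Bu in pentane at 0 °C should give 4-(benzyloxy)-1,1-dibromo-1a,6b-dihydro-1H-cyclopropa[b][1]benzofuran F1. Warming in EtOH with K2CO3 should open it through 7-(benzyloxy)-3-bromochromenylium bromide F2 to 7-(benzyloxy)-3-bromo-2-ethoxy-2H-chromene F3. The surplus halogen is then removed reductively: bromine–lithium exchange (t-BuLi, THF, −78 °C) gives [7-(benzyloxy)-2-ethoxy-2H-chromen-3-yl]lithium F4, and protonation with MeOH returns to the route at 5.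

Step 3. Enantiofacial discrimination in the aryl transfer may be insufficient, or the transfer may be slow, with this para-benzyloxyphenyl boronate and the 7-alkoxy-stabilised cation. The fallback sets out from 5 and replaces asymmetric catalysis by resolution. Addition of commercial 4-(benzyloxy)phenylmagnesium bromide (THF, 0 °C → rt) displaces the ethoxy group and should give the racemic flavene, that is 9 together with (2R)-7-(benzyloxy)-2-[4-(benzyloxy)phenyl]-2H-chromene F5. Preparative chromatography on a chiral stationary phase separates the two, F5 is discarded, and the (S)-enantiomer re-enters the route as 9.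

Step 5. The flavene may be consumed before it is trapped, by hydride-transfer disproportionation to flavylium salt and flavan or by cationic dimerisation. Facial selectivity at C4 may be low. Reversible opening of the allylic C2–O1 bond under protic acid may erode the configuration at C2. The fallback sets out from 9 and separates cation formation from the hydride-donating alkene. Mukaiyama hydration (Co(acac)2, PhSiH3, O2, i-PrOH/THF, rt) places the hydroxyl at the benzylic C4 and should give (2S)-7-(benzyloxy)-2-[4-(benzyloxy)phenyl]-3,4-dihydro-2H-chromen-4-ol F6 as a mixture of C4 epimers, which is of no consequence. F6 and 12 are then coupled with BF3·OEt2 in 1,4-dioxane/CH2Cl2 at −20 °C, where the alcohol ionises to the same cation 13; this returns to the route at 14.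

**Further compounds**

F1 | step 2 | 4-(benzyloxy)-1,1-dibromo-1a,6b-dihydro-1H-cyclopropa[b][1]benzofuran (racemic) | BrC1(Br)C2Oc3cc(OCc4ccccc4)ccc3C12
F2 | step 2 | 7-(benzyloxy)-3-bromochromenylium bromide | [Br-].Brc1cc2ccc(OCc3ccccc3)cc2[o+]c1
F3 | step 2 | 7-(benzyloxy)-3-bromo-2-ethoxy-2H-chromene (racemic) | CCOC1Oc2cc(OCc3ccccc3)ccc2C=C1Br
F4 | step 2 | [7-(benzyloxy)-2-ethoxy-2H-chromen-3-yl]lithium (racemic) | CCOC1Oc2cc(OCc3ccccc3)ccc2C=C1[Li]
F5 | step 3 | (2R)-7-(benzyloxy)-2-[4-(benzyloxy)phenyl]-2H-chromene | C1=C[C@H](c2ccc(OCc3ccccc3)cc2)Oc2cc(OCc3ccccc3)ccc12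
F6 | step 5 | (2S)-7-(benzyloxy)-2-[4-(benzyloxy)phenyl]-3,4-dihydro-2H-chromen-4-ol (both C4 epimers) | OC1C[C@@H](c2ccc(OCc3ccccc3)cc2)Oc2cc(OCc3ccccc3)ccc12
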